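Readings and results stem from a simulated flask for an exercise; noise was put on by code.

We charge 0.050 M substrate against 2.5 mM spent carrier, so each carrier has to serve 20.0 substrates, and the salt in the second phase must recharge it every time.

| flask | substrate | salt in the second phase | spent carrier | remark | time | volume of the second phase over the first |
|---|---|---|---|---|---|---|
| Tuesday's | 0.050 M | 0.098 M | 2.5 mM | run made earlier |  |  |
| Monday's | 0.050 M | 0.11 M | 2.5 mM | run made earlier |  |  |
| birch | 0.050 M | 0.0800 M | 2.5 mM |  | 2.0 min | 1.0 |
| larch | 0.050 M | 0.120 M | 2.5 mM |  | 2.0 min | 1.0 |
| cedar | 0.050 M | 0.150 M | 2.5 mM |  | 2.0 min | 1.0 |

| Tuesday's: time / s | Tuesday's: product / % | Monday's: time / s | Monday's: product / % |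
|---|---|---|---|
| 10.0 | 4 | 10.0 | 5 |
| 15.0 | 6 | 30.0 | 14 |
| 40.0 | 18 | 50.0 | 20 |
| 80.0 | 27 | 80.0 | 29 |

(standard deviation of a reading: 1.5 percentage points)

- charges count per volume of the first phase; a concentration in a rate is the amount of a species over the volume of its own phase; every rate counts per litre of the first phase
- the numbers in the tables scatter by 1.5 percentage points (one standard deviation)
- the earlier runs hold the two phases in the same ratio of volumes as the flask asked about
- "hardly changes" means that all values lie within two and a half points (for a concentration: within two and a half percent of the largest)

* amount of product at the end, in percent of the substrate charged for birch, larch, cedar, in this order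
* the shape of the row from first to last (rises all the way / rises, then falls / falls, then rises / hardly changes / falls all the way)

The percent of substrate left gives an apparent, pseudo-first-order constant. Averaged over both runs, it is 0.00499 s⁻¹ in the early windows and 0.00344 s⁻¹ in the late ones. We read this drop as working carrier being lost. Dividing the rate of that loss by the rate of product formation removes the clock. Between the window centres about 14.0% of the charge reacts, which gives the reading 0.111, the carrier lost per product formed. The readings give this ratio only roughly.

The same two constants give the ladder:

| Rung | Time | What the flask does |
|---|---|---|
| One carrier turnover | 10.0 s | Cycles many times |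
| Loss of working carrier | 129 s | Slows during the run |
| Substrate life at the early constant | 200 s | Much substrate remains |

One carrier turnover takes less time than the loss of working carrier, and that loss takes less time than the substrate life.

Our own reckoning continues the fall in the constant over the last stretch and gives about 33.4%. Monday's 29% against Tuesday's 27% is a gap of 2 percentage points at a scatter of 1.5 points per reading, over a salt step from 0.098 M to 0.11 M, so these runs do not tell how the row moves between 0.0800 M and 0.150 M. We commit to that level for the row and to no shape.

The forecast differs: it gives 37.5%, 40% and 41.5%, and its shape is "rises all the way", while judging that “the salt dependence is weak and poorly fixed”.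

The flask gives 34.3%, 35.2% and 35.5%, and the row hardly changes.

    substrate + fresh carrier → product + spent carrier (k = 2.60 M⁻¹ s⁻¹)
    spent carrier + salt in the second phase ⇌ fresh carrier + spent salt in the second phase (K = 1.30, k = 17.0 M⁻¹ s⁻¹)
    2 fresh carrier → spent catalyst (k = 2.80 M⁻¹ s⁻¹)

Counted from the end states, the ratio we read as 0.111 is 0.0761 in birch and 0.0806 in cedar. Spent catalyst and the short time given act together as part of the reason for the flat row. Without the reaction of 2 fresh carrier to spent catalyst, cedar gives 49.6% instead of 35.5%, and ten times the time gives 74.7%. From birch to cedar the gain is 1.2 points, and without that reaction it is 3.8 points.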